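Count the substrate's half-lives in each flask before reckoning any yield.

common to all: substrate 0.050 M
- noon: coupling partner 0.060 M; free catalyst 0.042 mM; run made earlier
- dawn: coupling partner 0.060 M; free catalyst 0.26 mM; run made earlier
- alder: coupling partner 0.0600 M; free catalyst 0.40 mM; time 25 min
- elm: coupling partner 0.0600 M; free catalyst 0.20 mM; time 25 min
- cedar: coupling partner 0.0600 M; free catalyst 0.10 mM; time 25 min
- larch: coupling partner 0.0600 M; free catalyst 0.050 mM; time 25 min

| run | time / min | product / % |
|---|---|---|
| noon | 4.00 | 3 |
| noon | 8.00 | 10 |
| noon | 12.0 | 8 |
| noon | 20.0 | 10 |
| dawn | 2.00 | 8 |
| dawn | 6.00 | 19 |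
| dawn | 12.0 | 37 |
| dawn | 20.0 | 59 |

(scatter of a reading: 2 percentage points)

1. all flasks from highest to lowest amount of product, in percent of the substrate charged, at 25 min (alder / elm / cedar / larch)
2. the same order at 2.5 min (alder / elm / cedar / larch)
3. the amount of product, in percent of the substrate charged of the flask you put first, at 25 min
4. the amount of product, in percent of the substrate charged of the flask you put last, at 25 min



Product seems to go with catalyst: noon's last reading is 0.169 of dawn's, on 0.162 of its catalyst. Noon's flat last readings span 2 percentage points, the size of the stated scatter, so they are read here as scatter, not as a stall.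

Two extreme flasks can then be solved in the head, both scaled from dawn's last reading. In the first, a straight line (zero order), dawn's slope of 0.0295 min⁻¹ as a fraction of the charge scales with catalyst. The line gives larch 14.2% and alder 113%, which overruns the charge, so for alder that extreme is taken as complete conversion.

In the second, pseudo-first-order in substrate, each half-life takes the same fraction of what is left. Dawn's reading gives 15.5 min, the substrate half-life at the dawn catalyst charge, and this reckoning takes it to shorten in proportion as catalyst rises. Alder then counts 2.47 half-lives, reckoned as 82.0% product; larch counts 0.309, reckoned as 19.3%.

Dawn's slope after 12.0 min is 0.892 of its earlier slope, while the mean substrate left falls to 0.638 of its earlier value. Taken with their scatter, dawn's readings therefore lie between the extremes, and this reckoning expects the flasks there too, within that scatter. This reckoning carries the half-life figures and ranks alder first and larch last at either time, since alder has the highest catalyst charge and larch the lowest.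

The forecast, on the suggestion that “the catalyst dies after a fixed number of turnovers”, gives alder > elm > cedar > larch at 25 min, alder > elm > cedar > larch at 2.5 min, 90% for alder and 12% for larch.

The flasks give alder > elm > cedar > larch at 25 min and alder > elm > cedar > larch at 2.5 min, with alder at 81.3% and larch at 17.2%.

    coupling partner + free catalyst → catalyst intermediate A (k = 800 L mol⁻¹ min⁻¹)
    catalyst intermediate C → catalyst intermediate D (k = 51.0 min⁻¹)
    catalyst intermediate D → free catalyst + product (k = 1600 min⁻¹)
    substrate + catalyst intermediate B ⇌ catalyst intermediate C (K = 6.70 L mol⁻¹, k = 700 L mol⁻¹ min⁻¹)
    free catalyst ⇌ dormant form (K = 0.210, k = 0.00810 min⁻¹)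
    catalyst intermediate A ⇌ by-product + catalyst intermediate B (K = 1.50 M, k = 210 min⁻¹)

Alder stands 0.70 points under its count, less than the scatter of the reading behind that count, and larch lies between its two extremes. A neighbour of larch with 0.013 M of substrate has the same count, so 19.3% is reckoned, and it gives 22.4%; the straight line reckons 54.5%. Neither alder nor larch has come to rest at 25 min: alder keeps 19% of its substrate, larch 83%. At ten times the time alder reaches 100%, its substrate, the limiting reagent, down to 0%, with 16.0% of the coupling partner left. Larch, counting 3.09 half-lives, reckons 88.3% and reaches 88.0%, with 12.0% of its substrate unreacted.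

The earlier runs and the new flask stem from a simulated flask for an exercise, and the scatter is random.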